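**Retrosynthetic overview**
- Isocycloheterophyllin comes, by fluoride desilylation in the last step, from its tris-TIPS ether. That ether comes in one palladium-catalysed cascade from an acyclic ortho-hydroxyaryl ynone whose ring B oxygen (ortho to the alkyne) carries a 2-aryloxyallyl tert-butyl carbonate.
- Enabling feature: C3 is the α-carbon of the ring C pyranone and is unmasked as a C3–palladium bond when the ring A phenol oxygen (O1) adds to alkyne carbon C2. The oxepine atoms CH2–C(=CMe2)–O–C2' form a 2-aryloxyallyl unit tethered through the ring B oxygen, so its CH2 end lies one reductive elimination from C3 and closes the seven-membered ring C2–C3–CH2–C(=CMe2)–O–C2'–C1'.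
- The ynone comes from a ring A aldehyde and a ring B arylalkyne (acetylide addition, then MnO2).
- The ring A aldehyde comes from 2,4,6-trihydroxybenzaldehyde: a chelation-directed propargyl Claisen/electrocyclisation builds the dimethylpyran ring, then a para-Claisen–Cope relay places the prenyl group and frees the phenol that becomes O1. The ring B alkyne comes from 2,4,5-trihydroxybenzaldehyde (Ohira–Bestmann, O–H insertion, Horner–Wadsworth–Emmons with acetone, DIBAL-H, Boc2O).
- Ring order: dimethylpyran ring (step 3), then ring C pyranone and the oxepine ring together (step 14).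

Key step: step 14

Remark on the chemistry: the target has no stereocentre and no stereogenic double bond, so no stereocontrol is needed; the racemic stereocentres that appear in a phosphonate, a dienone and a carbinol are destroyed within the route.

Step 1
Reactants: 1 2,4,6-trihydroxybenzaldehyde
Product: 2 2,6-dihydroxy-4-(2-methylbut-3-yn-2-yloxy)benzaldehyde
Conditions: K2CO3, KI, CuI (cat.), acetone, reflux
Reagents that add atoms: 3-chloro-3-methylbut-1-yne, C#CC(C)(C)Cl
Why: Copper-assisted Williamson O-alkylation with a tertiary propargylic chloride should occur at the 4-OH, which is para to the formyl group, not hydrogen-bonded and the most acidic of the three phenols.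

Step 2
Reactants: 2 2,6-dihydroxy-4-(2-methylbut-3-yn-2-yloxy)benzaldehyde
Product: 3 2-hydroxy-4-(2-methylbut-3-yn-2-yloxy)-6-(triisopropylsilyloxy)benzaldehyde
Conditions: TIPSCl (1.1 equiv), imidazole, DMF, 0 °C to rt
Reagents that add atoms: triisopropylsilyl chloride, CC(C)[Si](Cl)(C(C)C)C(C)C
Why: Silylation of one of two equivalent ortho-phenols should stop at the mono-ether, because the remaining OH is then locked in a strong hydrogen bond to the aldehyde and is too hindered for a second TIPS group.

Step 3
Reactants: 3 2-hydroxy-4-(2-methylbut-3-yn-2-yloxy)-6-(triisopropylsilyloxy)benzaldehyde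
Product: 6 5-hydroxy-2,2-dimethyl-7-(triisopropylsilyloxy)-2H-chromene-6-carbaldehyde, via allenylphenol 4 (not isolated), via ortho-quinone methide 5 (not isolated)
Conditions: PhNEt2, 170 °C
Reagents that add atoms: none
Why: This is an aryl propargyl ether Claisen rearrangement followed by enolisation, 1,5-hydrogen shift and oxa-6π electrocyclisation, in which the hydrogen-bonded ortho-hydroxy aldehyde fixes double-bond character in the C3–C4 bond so that the shift should go to C3 (next to the chelated OH) and the freed O4, not the chelated O2, should close the pyran.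

Step 4
Reactants: 6 5-hydroxy-2,2-dimethyl-7-(triisopropylsilyloxy)-2H-chromene-6-carbaldehyde
Product: 7 2,2-dimethyl-5-(3-methylbut-2-enyloxy)-7-(triisopropylsilyloxy)-2H-chromene-6-carbaldehyde
Conditions: prenyl bromide, K2CO3, acetone, reflux
Reagents that add atoms: 1-bromo-3-methylbut-2-ene, CC(C)=CCBr
Why: Williamson etherification of the only free (chelated) phenol with an allylic bromide should give the prenyl ether, the TIPS ether being stable to anhydrous carbonate in acetone.

Step 5
Reactants: 7 2,2-dimethyl-5-(3-methylbut-2-enyloxy)-7-(triisopropylsilyloxy)-2H-chromene-6-carbaldehyde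
Product: 9 5-hydroxy-2,2-dimethyl-8-(3-methylbut-2-enyl)-7-(triisopropylsilyloxy)-2H-chromene-6-carbaldehyde, via ortho-dienone 8 (not isolated)
Conditions: PhNEt2, 180 °C
Reagents that add atoms: none
Why: In this para-Claisen rearrangement (Claisen then Cope) both ortho positions of the prenyl ether are substituted, so the ortho-dienone cannot tautomerise and should relay the allyl group by a second [3,3] shift to the only free ring carbon C8, which restores the normal prenyl connectivity and frees the C5 hydroxyl next to the pyran ring.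

Step 6
Reactants: 10 2,4,5-trihydroxybenzaldehyde
Product: 11 2-hydroxy-4,5-bis(triisopropylsilyloxy)benzaldehyde
Conditions: TIPSCl (2.2 equiv), imidazole, DMF, 0 °C to rt
Reagents that add atoms: triisopropylsilyl chloride, CC(C)[Si](Cl)(C(C)C)C(C)C
Why: Silylation should take the two catechol phenols and leave the 2-OH, which is hydrogen-bonded to the aldehyde and the least reactive.

Step 7
Reactants: 11 2-hydroxy-4,5-bis(triisopropylsilyloxy)benzaldehyde
Product: 12 2-ethynyl-4,5-bis(triisopropylsilyloxy)phenol
Conditions: dimethyl (1-diazo-2-oxopropyl)phosphonate, K2CO3, MeOH, 0 °C to rt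
Reagents that add atoms: dimethyl (1-diazo-2-oxopropyl)phosphonate, CC(=O)C(=[N+]=[N-])P(=O)(OC)OC
Why: Ohira–Bestmann (Seyferth–Gilbert) homologation should convert the aldehyde into the terminal alkyne while the phenol is carried as its phenoxide and the aryl TIPS ethers survive carbonate in methanol at room temperature.

Step 8
Reactants: 12 2-ethynyl-4,5-bis(triisopropylsilyloxy)phenol
Product: 13 ethyl 2-(diethoxyphosphoryl)-2-[2-ethynyl-4,5-bis(triisopropylsilyloxy)phenoxy]acetate (racemic)
Conditions: ethyl 2-diazo-2-(diethoxyphosphoryl)acetate, Rh2(OAc)4 (1 mol%), PhMe, 80 °C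
Reagents that add atoms: ethyl 2-diazo-2-(diethoxyphosphoryl)acetate, CCOC(=O)C(=[N+]=[N-])P(=O)(OCC)OCC
Why: Rhodium carbenoid O–H insertion into the phenol should outrun cyclopropenation of the terminal alkyne for this acceptor/acceptor carbenoid; the new stereocentre forms racemic and is removed in step 9.

Step 9
Reactants: 13 ethyl 2-(diethoxyphosphoryl)-2-[2-ethynyl-4,5-bis(triisopropylsilyloxy)phenoxy]acetate
Product: 14 ethyl 2-[2-ethynyl-4,5-bis(triisopropylsilyloxy)phenoxy]-3-methylbut-2-enoate
Conditions: NaH (1.05 equiv), THF, 0 °C; acetone, 0 °C to reflux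
Reagents that add atoms: acetone, CC(C)=O
Why: Horner–Wadsworth–Emmons olefination of acetone should give the tetrasubstituted α-aryloxy enoate, the phosphonate C–H being far more acidic than the alkyne C–H and the two β-methyl groups leaving no E/Z question.

Step 10
Reactants: 14 ethyl 2-[2-ethynyl-4,5-bis(triisopropylsilyloxy)phenoxy]-3-methylbut-2-enoate
Product: 15 2-[2-ethynyl-4,5-bis(triisopropylsilyloxy)phenoxy]-3-methylbut-2-en-1-ol
Conditions: DIBAL-H (2.2 equiv), CH2Cl2, –78 °C; Rochelle salt
Reagents that add atoms: none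
Why: DIBAL-H 1,2-reduction of the unsaturated ester should give the allylic alcohol at low temperature without hydroalumination of the alkyne.

Step 11
Reactants: 15 2-[2-ethynyl-4,5-bis(triisopropylsilyloxy)phenoxy]-3-methylbut-2-en-1-ol
Product: 16 tert-butyl 2-[2-ethynyl-4,5-bis(triisopropylsilyloxy)phenoxy]-3-methylbut-2-enyl carbonate
Conditions: Boc2O, DMAP (10 mol%), CH2Cl2, 0 °C to rt
Reagents that add atoms: di-tert-butyl dicarbonate, CC(C)(C)OC(=O)OC(=O)OC(C)(C)C
Why: DMAP-catalysed O-acylation of the primary allylic alcohol should give the mixed tert-butyl carbonate, chosen because it resists nucleophiles in step 12 and releases a non-nucleophilic base in step 14.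

Step 12
Reactants: 9 5-hydroxy-2,2-dimethyl-8-(3-methylbut-2-enyl)-7-(triisopropylsilyloxy)-2H-chromene-6-carbaldehyde; 16 tert-butyl 2-[2-ethynyl-4,5-bis(triisopropylsilyloxy)phenoxy]-3-methylbut-2-enyl carbonate
Product: 18 racemic propargylic alcohol (ring A aryl–CH(OH)–C≡C–ring B aryl), via lithium acetylide 17 (not isolated)
Conditions: LiHMDS (2.2 equiv), THF, –78 to –20 °C; aq. NH4Cl
Reagents that add atoms: none
Why: Addition of a lithium acetylide to the aldehyde (the phenol being carried as its lithium phenoxide) should give the carbinol, LiHMDS being basic enough for the arylalkyne but too hindered to attack the carbonate; the carbinol stereocentre is racemic and is oxidised away in step 13.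

Step 13
Reactants: 18 racemic propargylic alcohol
Product: 19 ortho-hydroxyaryl ynone (ring A aryl–C(=O)–C≡C–ring B aryl)
Conditions: MnO2, CH2Cl2, rt
Reagents that add atoms: none
Why: MnO2 oxidation of the benzylic propargylic alcohol should give the ynone under neutral conditions that leave the free phenol, the silyl ethers and the carbonate untouched.

Step 14
Reactants: 19 ortho-hydroxyaryl ynone
Product: 21 tris-TIPS ether of isocycloheterophyllin, via vinyl-allyl palladacycle 20 (not isolated)
Conditions: Pd(PPh3)4 (10 mol%), THF, 60 °C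
Reagents that add atoms: none
Why: Proposed new method: zerovalent palladium ionises the allylic tert-butyl carbonate (loss of CO2) to a 2-aryloxy-π-allyl palladium cation whose tert-butoxide counter-ion deprotonates the chelated ring A phenol; the cationic metal, held next to the ynone by the ring B oxygen tether, activates the alkyne for anti attack of the phenoxide on C2, and the resulting C3–palladium σ-allyl species reductively eliminates to form the C3–CH2 bond. The closest known reaction type is the oxy- or aminopalladation/reductive elimination of ortho-alkynylphenols and ortho-alkynylanilides with allyl carbonates that gives 3-allylbenzofurans and 3-allylindoles, here extended to an ortho-hydroxyaryl ynone and run intramolecularly. The ring C pyranone closes by 6-endo-dig anti-oxypalladation (O1–C2 bond), and the oxepine closes by C(sp2)–C(sp3) reductive elimination from an eight-membered palladacycle, a ring contraction to the seven-membered ring. No stereocentre is formed and the new tetrasubstituted enol ether carries two identical methyl groups, so no stereochemical element has to be controlled. The step needs 6-endo over 5-exo attack (the Michael polarisation of the ynone makes the aryl-bearing carbon C2 the electrophilic one), coupling at the CH2 and not the CMe2 allyl terminus (sterics, and the conjugated tetrasubstituted enol ether that results), reaction of only one ring A oxygen (the other is a TIPS ether), and C–C coupling ahead of simple protonation at C3 (base-free aprotic conditions, in which the phenoxide forms only after ionisation).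

Step 15
Reactants: 21 tris-TIPS ether of isocycloheterophyllin
Product: 22 isocycloheterophyllin
Conditions: TBAF (3.5 equiv), AcOH (3.5 equiv), THF, 0 °C, under argon
Reagents that add atoms: none
Why: Fluoride cleavage of the three aryl silyl ethers should be fast, the acetic acid buffer keeping the catechol protonated against air oxidation while the enol ether, chromene and prenyl groups are untouched.

**Compound list**
1 | 2,4,6-trihydroxybenzaldehyde | O=Cc1c(O)cc(O)cc1O | starting material
2 | 2,6-dihydroxy-4-(2-methylbut-3-yn-2-yloxy)benzaldehyde | O=Cc1c(O)cc(OC(C)(C)C#C)cc1O | intermediate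
3 | 2-hydroxy-4-(2-methylbut-3-yn-2-yloxy)-6-(triisopropylsilyloxy)benzaldehyde | O=Cc1c(O)cc(OC(C)(C)C#C)cc1O[Si](C(C)C)(C(C)C)C(C)C | intermediate
4 | 2,4-dihydroxy-3-(3-methylbuta-1,2-dienyl)-6-(triisopropylsilyloxy)benzaldehyde (allenylphenol, not isolated) | O=Cc1c(O)c(C=C=C(C)C)c(O)cc1O[Si](C(C)C)(C(C)C)C(C)C | intermediate
5 | 2-hydroxy-3-(3-methylbut-2-enylidene)-4-oxo-6-(triisopropylsilyloxy)cyclohexa-1,5-diene-1-carbaldehyde (ortho-quinone methide, side chain cis to the ring ketone, not isolated) | O=CC1=C(O)/C(=C/C=C(C)C)C(=O)C=C1O[Si](C(C)C)(C(C)C)C(C)C | intermediate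
6 | 5-hydroxy-2,2-dimethyl-7-(triisopropylsilyloxy)-2H-chromene-6-carbaldehyde | O=Cc1c(O)c2C=CC(C)(C)Oc2cc1O[Si](C(C)C)(C(C)C)C(C)C | intermediate
7 | 2,2-dimethyl-5-(3-methylbut-2-enyloxy)-7-(triisopropylsilyloxy)-2H-chromene-6-carbaldehyde | O=Cc1c(OCC=C(C)C)c2C=CC(C)(C)Oc2cc1O[Si](C(C)C)(C(C)C)C(C)C | intermediate
8 | 2,2-dimethyl-6-(2-methylbut-3-en-2-yl)-5-oxo-7-(triisopropylsilyloxy)-5,6-dihydro-2H-chromene-6-carbaldehyde (ortho-dienone, racemic, not isolated) | O=CC1(C(C)(C)C=C)C(=O)C2=C(OC(C)(C)C=C2)C=C1O[Si](C(C)C)(C(C)C)C(C)C | intermediate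
9 | 5-hydroxy-2,2-dimethyl-8-(3-methylbut-2-enyl)-7-(triisopropylsilyloxy)-2H-chromene-6-carbaldehyde | O=Cc1c(O)c2C=CC(C)(C)Oc2c(CC=C(C)C)c1O[Si](C(C)C)(C(C)C)C(C)C | intermediate
10 | 2,4,5-trihydroxybenzaldehyde | O=Cc1cc(O)c(O)cc1O | starting material
11 | 2-hydroxy-4,5-bis(triisopropylsilyloxy)benzaldehyde | O=Cc1cc(O[Si](C(C)C)(C(C)C)C(C)C)c(O[Si](C(C)C)(C(C)C)C(C)C)cc1O | intermediate
12 | 2-ethynyl-4,5-bis(triisopropylsilyloxy)phenol | C#Cc1cc(O[Si](C(C)C)(C(C)C)C(C)C)c(O[Si](C(C)C)(C(C)C)C(C)C)cc1O | intermediate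
13 | ethyl 2-(diethoxyphosphoryl)-2-[2-ethynyl-4,5-bis(triisopropylsilyloxy)phenoxy]acetate (racemic) | CCOC(=O)C(Oc1cc(O[Si](C(C)C)(C(C)C)C(C)C)c(O[Si](C(C)C)(C(C)C)C(C)C)cc1C#C)P(=O)(OCC)OCC | intermediate
14 | ethyl 2-[2-ethynyl-4,5-bis(triisopropylsilyloxy)phenoxy]-3-methylbut-2-enoate | CCOC(=O)C(Oc1cc(O[Si](C(C)C)(C(C)C)C(C)C)c(O[Si](C(C)C)(C(C)C)C(C)C)cc1C#C)=C(C)C | intermediate
15 | 2-[2-ethynyl-4,5-bis(triisopropylsilyloxy)phenoxy]-3-methylbut-2-en-1-ol | OCC(Oc1cc(O[Si](C(C)C)(C(C)C)C(C)C)c(O[Si](C(C)C)(C(C)C)C(C)C)cc1C#C)=C(C)C | intermediate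
16 | tert-butyl 2-[2-ethynyl-4,5-bis(triisopropylsilyloxy)phenoxy]-3-methylbut-2-enyl carbonate | CC(C)(C)OC(=O)OCC(Oc1cc(O[Si](C(C)C)(C(C)C)C(C)C)c(O[Si](C(C)C)(C(C)C)C(C)C)cc1C#C)=C(C)C | intermediate
17 | lithium acetylide of 16 (not isolated) | CC(C)(C)OC(=O)OCC(Oc1cc(O[Si](C(C)C)(C(C)C)C(C)C)c(O[Si](C(C)C)(C(C)C)C(C)C)cc1C#C[Li])=C(C)C | intermediate
18 | racemic propargylic alcohol: 1-[5-hydroxy-2,2-dimethyl-8-(3-methylbut-2-enyl)-7-(triisopropylsilyloxy)-2H-chromen-6-yl]-3-[2-(1-(tert-butoxycarbonyloxy)-3-methylbut-2-en-2-yloxy)-4,5-bis(triisopropylsilyloxy)phenyl]prop-2-yn-1-ol | CC(C)(C)OC(=O)OCC(Oc1cc(O[Si](C(C)C)(C(C)C)C(C)C)c(O[Si](C(C)C)(C(C)C)C(C)C)cc1C#CC(O)c1c(O)c2C=CC(C)(C)Oc2c(CC=C(C)C)c1O[Si](C(C)C)(C(C)C)C(C)C)=C(C)C | intermediate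
19 | ortho-hydroxyaryl ynone: the prop-2-yn-1-one corresponding to 18 | CC(C)(C)OC(=O)OCC(Oc1cc(O[Si](C(C)C)(C(C)C)C(C)C)c(O[Si](C(C)C)(C(C)C)C(C)C)cc1C#CC(=O)c1c(O)c2C=CC(C)(C)Oc2c(CC=C(C)C)c1O[Si](C(C)C)(C(C)C)C(C)C)=C(C)C | intermediate
20 | eight-membered palladacycle of divalent palladium bonded to C3 of the new pyranone and to the allyl CH2 (one PPh3 shown, not isolated) | CC(C)=CCc1c2c(c3oc4c(c(=O)c3c1O[Si](C(C)C)(C(C)C)C(C)C)[Pd-]([P+](c5ccccc5)(c5ccccc5)c5ccccc5)CC(=C(C)C)Oc1cc(O[Si](C(C)C)(C(C)C)C(C)C)c(O[Si](C(C)C)(C(C)C)C(C)C)cc1-4)C=CC(C)(C)O2 | intermediate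
21 | tris-TIPS ether of isocycloheterophyllin (silyl groups on the C5 oxygen of ring A and on both catechol oxygens of ring B) | CC(C)=CCc1c2c(c3oc4c(c(=O)c3c1O[Si](C(C)C)(C(C)C)C(C)C)CC(=C(C)C)Oc1cc(O[Si](C(C)C)(C(C)C)C(C)C)c(O[Si](C(C)C)(C(C)C)C(C)C)cc1-4)C=CC(C)(C)O2 | intermediate
22 | isocycloheterophyllin | CC(C)=CCc1c2c(c3oc4c(c(=O)c3c1O)CC(=C(C)C)Oc1cc(O)c(O)cc1-4)C=CC(C)(C)O2 | target

**Totals and risks**
Total step count: 15. Longest linear sequence: 10 steps (steps 6 to 15, from 2,4,5-trihydroxybenzaldehyde); the ring A branch (steps 1 to 5) joins at step 12.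

Steps most likely to fail:

1. Step 14. The phenoxide may add to the ynone without the metal (or under catalysis by free phosphine) and be protonated at C3 before any C–C coupling; the tetrasubstituted allylic carbonate may also ionise too slowly, or closure may go 5-exo. Fallback, from 19 back to 21: conjugate addition of pyrrolidine (1 equiv, THF, rt) to the ynone should give the β-pyrrolidinyl enaminone F1. With Pd(PPh3)4 in THF at 60 °C the enaminone α-carbon (the future C3) should attack the CH2 end of the 2-aryloxy-π-allyl unit (Tsuji–Trost allylation with an enamine-type nucleophile). The resulting iminium is then captured by the ring A phenol with loss of pyrrolidine (the usual chromone annulation of ortho-hydroxyaryl enaminones), which returns to 21.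

2. Step 5. The ortho-dienone may lose its formyl group, or the prenyl ether may cleave ionically, instead of undergoing the second sigmatropic shift. Fallback, from 6 back to 9 (steps 4 and 5 are bypassed): iodination at C8, the only free ring carbon and para to the free phenol (NIS, DMF, 0 °C), should give 5-hydroxy-8-iodo-2,2-dimethyl-7-(triisopropylsilyloxy)-2H-chromene-6-carbaldehyde F2. Stille coupling with tributyl(3-methylbut-2-enyl)stannane (Pd(PPh3)4, DMF, 90 °C) should then give 9.

3. Step 12. Addition may stall because the aldehyde is deactivated as its phenoxide and flanked by two ortho substituents, and carbonate transfer may set in on warming. Fallback, from 9 back to 19: the phenol is silylated (TESOTf, 2,6-lutidine, CH2Cl2, –78 °C) to the TES ether F3. Lithium acetylide 17 should add to this neutral aldehyde at –78 °C to give the carbinol F4, MnO2 should give the TES-protected ynone F5, and Et3N·3HF in THF at 0 °C should remove the labile ortho-carbonyl TES ether without forming a phenoxide, returning to 19.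

**Further compounds**
F1 | step 14 | β-pyrrolidinyl enaminone from 19 (pyrrolidine on the ring B-bearing carbon, E/Z not defined) | CC(C)(C)OC(=O)OCC(Oc1cc(O[Si](C(C)C)(C(C)C)C(C)C)c(O[Si](C(C)C)(C(C)C)C(C)C)cc1C(=CC(=O)c1c(O)c2C=CC(C)(C)Oc2c(CC=C(C)C)c1O[Si](C(C)C)(C(C)C)C(C)C)N1CCCC1)=C(C)C
F2 | step 5 | 5-hydroxy-8-iodo-2,2-dimethyl-7-(triisopropylsilyloxy)-2H-chromene-6-carbaldehyde | O=Cc1c(O)c2C=CC(C)(C)Oc2c(I)c1O[Si](C(C)C)(C(C)C)C(C)C
F3 | step 12 | 2,2-dimethyl-8-(3-methylbut-2-enyl)-5-(triethylsilyloxy)-7-(triisopropylsilyloxy)-2H-chromene-6-carbaldehyde | O=Cc1c(O[Si](CC)(CC)CC)c2C=CC(C)(C)Oc2c(CC=C(C)C)c1O[Si](C(C)C)(C(C)C)C(C)C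
F4 | step 12 | TES ether of propargylic alcohol 18 (racemic) | CC(C)(C)OC(=O)OCC(Oc1cc(O[Si](C(C)C)(C(C)C)C(C)C)c(O[Si](C(C)C)(C(C)C)C(C)C)cc1C#CC(O)c1c(O[Si](CC)(CC)CC)c2C=CC(C)(C)Oc2c(CC=C(C)C)c1O[Si](C(C)C)(C(C)C)C(C)C)=C(C)C
F5 | step 12 | TES ether of ynone 19 | CC(C)(C)OC(=O)OCC(Oc1cc(O[Si](C(C)C)(C(C)C)C(C)C)c(O[Si](C(C)C)(C(C)C)C(C)C)cc1C#CC(=O)c1c(O[Si](CC)(CC)CC)c2C=CC(C)(C)Oc2c(CC=C(C)C)c1O[Si](C(C)C)(C(C)C)C(C)C)=C(C)C
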